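The tetrahydrofuran ring (O1, C2 guaiacyl, C3 CH2OH, C4 aroyl, C5) is cut at C3–C4. The key step exploits two features: C3 with its hydroxymethyl arm is what a terminal epoxide leaves after homolytic opening, and C4 with its exocyclic aryl-bearing carbon is an arylalkyne carbon tied to O1 through C5. Cp2TiCl (trivalent titanium) opens the epoxide, the C3 radical closes the ring 5-exo-dig, C3 is set trans to the C2 aryl group and the primary alcohol is freed, all in one operation. The precursor is an enantioenriched erythro 1-aryl-2,3-epoxypropyl 3-arylprop-2-ynyl ether with both phenols benzylated; its benzylic centre (future C2) comes from a Sharpless kinetic resolution.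

Key step: step 6

Assumption: 4-(benzyloxy)-3-methoxybenzaldehyde (1) and 4-bromo-2,6-dimethoxyphenol (7) are taken as purchasable, and the benzylidene double bond of 10 is drawn Z although either geometry would serve, because steps 7 and 8 erase it.

Step 1
Reactants: 1 4-(benzyloxy)-3-methoxybenzaldehyde (O-benzylvanillin); 2 vinylmagnesium bromide
Product: 3 rac-1-[4-(benzyloxy)-3-methoxyphenyl]prop-2-en-1-ol
Conditions: THF, −78 → 0 °C; sat. aq. NH4Cl
Reagents that add atoms: none
Why: Grignard 1,2-addition of the vinyl nucleophile to the aryl aldehyde should give the racemic secondary allylic alcohol, and no stereocontrol is sought because the next step resolves it.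

Step 2
Reactants: 3 rac-1-[4-(benzyloxy)-3-methoxyphenyl]prop-2-en-1-ol
Product: 4 (R)-[4-(benzyloxy)-3-methoxyphenyl][(2S)-oxiran-2-yl]methanol (erythro epoxy alcohol)
Conditions: Ti(OiPr)4 (0.2 equiv), D-(−)-diisopropyl tartrate (0.25 equiv), t-BuOOH (0.45 equiv), 4 Å MS, CH2Cl2, −20 °C
Reagents that add atoms: tert-butyl hydroperoxide, CC(C)(C)OO
Why: Sharpless asymmetric epoxidation run as a kinetic resolution: the titanium D-(−)-tartrate complex should epoxidise the (S)-carbinol far faster than its antipode and on the alkene face that gives the erythro epoxy alcohol, so with less than half an equivalent of oxidant the benzylic centre (future C2) is selected by the resolution, the epoxide centre is set by the reagent, and the unreacted (R)-enantiomer of 3 is removed by chromatography.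

Step 3
Reactants: 4 (R)-[4-(benzyloxy)-3-methoxyphenyl][(2S)-oxiran-2-yl]methanol; 5 propargyl bromide
Product: 6 (2S)-2-{(R)-[4-(benzyloxy)-3-methoxyphenyl](prop-2-yn-1-yloxy)methyl}oxirane
Conditions: NaH, n-Bu4NI (cat.), THF, −20 → 0 °C (alkoxide generated with 5 already present)
Reagents that add atoms: none
Why: Williamson ether synthesis in which the sodium alkoxide is formed cold in the presence of the reactive propargylic bromide, so that SN2 capture on oxygen should outrun Payne migration of the epoxide and neither stereocentre is touched.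

Step 4
Reactants: 7 4-bromo-2,6-dimethoxyphenol
Product: 8 2-(benzyloxy)-5-bromo-1,3-dimethoxybenzene
Conditions: BnBr, K2CO3, DMF, rt
Reagents that add atoms: benzyl bromide, BrCc1ccccc1
Why: Williamson O-benzylation of the phenoxide under mild carbonate conditions, to which the aryl bromide is inert.

Step 5
Reactants: 6 (2S)-2-{(R)-[4-(benzyloxy)-3-methoxyphenyl](prop-2-yn-1-yloxy)methyl}oxirane; 8 2-(benzyloxy)-5-bromo-1,3-dimethoxybenzene
Product: 9 (2S)-2-{(R)-[4-(benzyloxy)-3-methoxyphenyl]({3-[4-(benzyloxy)-3,5-dimethoxyphenyl]prop-2-yn-1-yl}oxy)methyl}oxirane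
Conditions: Pd(PhCN)2Cl2 (cat.), P(t-Bu)3 (cat.), CuI (cat.), i-Pr2NH, dioxane, rt, degassed
Reagents that add atoms: none
Why: Sonogashira coupling of the terminal alkyne with the aryl bromide under zerovalent palladium/bulky phosphine catalysis at room temperature, where the hindered amine base should leave the terminal epoxide, the benzyl ethers and both stereocentres untouched.

Step 6
Reactants: 9 (2S)-2-{(R)-[4-(benzyloxy)-3-methoxyphenyl]({3-[4-(benzyloxy)-3,5-dimethoxyphenyl]prop-2-yn-1-yl}oxy)methyl}oxirane
Product: 10 [(2S,3R,4Z)-2-[4-(benzyloxy)-3-methoxyphenyl]-4-[4-(benzyloxy)-3,5-dimethoxybenzylidene]oxolan-3-yl]methanol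
Conditions: Cp2TiCl2 (2.5 equiv), Zn dust, THF, rt (green Cp2TiCl solution added dropwise to 9 in THF under argon); then dilute HCl
Reagents that add atoms: none
Why: Cp2TiCl (trivalent titanium) gives one electron to the epoxide, the C–O bond at the internal carbon breaks homolytically, and a β-titanoxy secondary radical results at the future C3 with the oxygen held as a titanium alkoxide on the CH2 group. This radical attacks the near alkyne carbon (future C4), forming C3–C4 and closing the tetrahydrofuran ring (O1, C2, C3, C4, C5) in the 5-exo-dig mode; the α-aryl vinyl radical is then capped by a second Cp2TiCl or by hydrogen abstraction from THF, and the acid quench releases the primary alcohol. The closest known reaction type is the titanocene-mediated reductive epoxide opening with 5-exo radical cyclisation (Nugent–RajanBabu chemistry), which is established for epoxy propargyl and allyl ethers as a way to 3-hydroxymethyl tetrahydrofurans. The one new stereocentre, C3, is controlled by the resolved C2 centre: in the chair-like 5-exo transition state the C2 aryl group sits pseudo-equatorial and the C3–CH2O arm ends up trans to it, while the planar radical makes the epoxide configuration irrelevant. The step needs cyclisation to win over capture of the C3 radical by a second titanium (which would end in reduction or β-alkoxide elimination), and this is secured by the short oxygen-containing tether, the aryl-activated alkyne and a low standing concentration of Cp2TiCl. The Z geometry drawn for the benzylidene group (aryl away from the C3 substituent) is of no consequence, since the next two steps remove that element.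

Step 7
Reactants: 10 [(2S,3R,4Z)-2-[4-(benzyloxy)-3-methoxyphenyl]-4-[4-(benzyloxy)-3,5-dimethoxybenzylidene]oxolan-3-yl]methanol
Product: 12 {(2S,3R,4R)-2-[4-(benzyloxy)-3-methoxyphenyl]-4-{[4-(benzyloxy)-3,5-dimethoxyphenyl](hydroxy)methyl}oxolan-3-yl}methanol (carbinol centre as a mixture), via benzylic organoborane 11 (not isolated)
Conditions: BH3·THF (3 equiv), THF, 0 °C → rt; then NaOH, H2O2, 0 °C → rt
Reagents that add atoms: hydrogen peroxide, OO
Why: Hydroboration–oxidation, in which borane should add syn across the trisubstituted styrenyl alkene with boron on the less substituted benzylic carbon and hydrogen on C4 (expected anti to the C3 arm, hence mainly 3,4-cis), and alkaline peroxide replaces boron by hydroxyl with retention; the carbinol centre is removed and C4 is corrected in step 8, so their ratios do not matter.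

Step 8
Reactants: 12 {(2S,3R,4R)-2-[4-(benzyloxy)-3-methoxyphenyl]-4-{[4-(benzyloxy)-3,5-dimethoxyphenyl](hydroxy)methyl}oxolan-3-yl}methanol
Product: 14 [4-(benzyloxy)-3,5-dimethoxyphenyl]{(3S,4R,5S)-5-[4-(benzyloxy)-3-methoxyphenyl]-4-(hydroxymethyl)oxolan-3-yl}methanone (2,3-trans-3,4-trans), via 3,4-cis ketone 13 (not isolated)
Conditions: MnO2 (activated, excess), CH2Cl2, rt; filter, concentrate; then DBU (0.3 equiv), toluene, rt
Reagents that add atoms: none
Why: Activated MnO2 should oxidise the benzylic alcohol selectively beside the primary aliphatic one, and DBU then equilibrates the ketone α-centre C4 through its enolate to the thermodynamically preferred isomer with the aroyl group trans to the C3 hydroxymethyl group, which fixes C4 as (S).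

Step 9
Reactants: 14 [4-(benzyloxy)-3,5-dimethoxyphenyl]{(3S,4R,5S)-5-[4-(benzyloxy)-3-methoxyphenyl]-4-(hydroxymethyl)oxolan-3-yl}methanone
Product: 15 (4-hydroxy-3,5-dimethoxyphenyl)[(3S,4R,5S)-5-(4-hydroxy-3-methoxyphenyl)-4-(hydroxymethyl)oxolan-3-yl]methanone (target; 2S,3R,4S in the O1/C2/C3/C4/C5 numbering)
Conditions: H2 (1 atm), 10% Pd/C, EtOAc, rt, stopped after two equivalents of H2
Reagents that add atoms: none
Why: Catalytic hydrogenolysis of the two aryl benzyl ethers over palladium on carbon in a neutral aprotic solvent should be much faster than reduction of the electron-rich aryl ketone or cleavage of the cyclic benzylic C2–O1 bond, and no stereocentre is affected.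

Compound list
1 | 4-(benzyloxy)-3-methoxybenzaldehyde (O-benzylvanillin) | COc1cc(C=O)ccc1OCc1ccccc1 | starting material
2 | vinylmagnesium bromide | C=C[Mg]Br | starting material
3 | rac-1-[4-(benzyloxy)-3-methoxyphenyl]prop-2-en-1-ol | C=CC(O)c1ccc(OCc2ccccc2)c(OC)c1 | intermediate
4 | (R)-[4-(benzyloxy)-3-methoxyphenyl][(2S)-oxiran-2-yl]methanol (erythro) | COc1cc([C@H]([C@@H]2CO2)O)ccc1OCc1ccccc1 | intermediate
5 | propargyl bromide (3-bromoprop-1-yne) | C#CCBr | starting material
6 | (2S)-2-{(R)-[4-(benzyloxy)-3-methoxyphenyl](prop-2-yn-1-yloxy)methyl}oxirane | COc1cc([C@H]([C@@H]2CO2)OCC#C)ccc1OCc1ccccc1 | intermediate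
7 | 4-bromo-2,6-dimethoxyphenol | COc1cc(Br)cc(OC)c1O | starting material
8 | 2-(benzyloxy)-5-bromo-1,3-dimethoxybenzene | COc1cc(Br)cc(OC)c1OCc1ccccc1 | intermediate
9 | (2S)-2-{(R)-[4-(benzyloxy)-3-methoxyphenyl]({3-[4-(benzyloxy)-3,5-dimethoxyphenyl]prop-2-yn-1-yl}oxy)methyl}oxirane (key-step precursor) | COc1cc([C@H]([C@@H]2CO2)OCC#Cc2cc(OC)c(OCc3ccccc3)c(OC)c2)ccc1OCc1ccccc1 | intermediate
10 | [(2S,3R,4Z)-2-[4-(benzyloxy)-3-methoxyphenyl]-4-[4-(benzyloxy)-3,5-dimethoxybenzylidene]oxolan-3-yl]methanol (key-step product) | COc1cc([C@H]2OC/C(=C\c3cc(OC)c(OCc4ccccc4)c(OC)c3)[C@@H]2CO)ccc1OCc1ccccc1 | intermediate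
11 | organoborane from 10: BH2 on the benzylic carbon, H on C4 cis-directing the new side chain to the C3 arm, hydroxyl carried as O–BH2 (borylated carbon as a mixture) | COc1cc([C@H]2OC[C@H](C(B)c3cc(OC)c(OCc4ccccc4)c(OC)c3)[C@@H]2COB)ccc1OCc1ccccc1 | intermediate
12 | {(2S,3R,4R)-2-[4-(benzyloxy)-3-methoxyphenyl]-4-{[4-(benzyloxy)-3,5-dimethoxyphenyl](hydroxy)methyl}oxolan-3-yl}methanol (carbinol centre undefined) | COc1cc([C@H]2OC[C@H](C(O)c3cc(OC)c(OCc4ccccc4)c(OC)c3)[C@@H]2CO)ccc1OCc1ccccc1 | intermediate
13 | [4-(benzyloxy)-3,5-dimethoxyphenyl]{(3R,4R,5S)-5-[4-(benzyloxy)-3-methoxyphenyl]-4-(hydroxymethyl)oxolan-3-yl}methanone (3,4-cis ketone) | COc1cc([C@H]2OC[C@H](C(=O)c3cc(OC)c(OCc4ccccc4)c(OC)c3)[C@@H]2CO)ccc1OCc1ccccc1 | intermediate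
14 | [4-(benzyloxy)-3,5-dimethoxyphenyl]{(3S,4R,5S)-5-[4-(benzyloxy)-3-methoxyphenyl]-4-(hydroxymethyl)oxolan-3-yl}methanone (all-trans ketone) | COc1cc([C@H]2OC[C@@H](C(=O)c3cc(OC)c(OCc4ccccc4)c(OC)c3)[C@@H]2CO)ccc1OCc1ccccc1 | intermediate
15 | (4-hydroxy-3,5-dimethoxyphenyl)[(3S,4R,5S)-5-(4-hydroxy-3-methoxyphenyl)-4-(hydroxymethyl)oxolan-3-yl]methanone | COc1cc([C@H]2OC[C@@H](C(=O)c3cc(OC)c(O)c(OC)c3)[C@@H]2CO)ccc1O | target

Total step count: 9
Longest linear sequence: 8 steps (steps 1, 2, 3, 5, 6, 7, 8, 9; step 4 is a one-step side branch).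

Steps most likely to fail

Step 6. The C3 radical may be captured by a second trivalent titanium before it cyclises, which would end in simple reduction or in loss of the propargyloxy group by β-elimination. The fallback generates the same radical in a tin hydride chain process with no metal radical trap and sets out from 9. The epoxide is hydrolysed at its CH2 carbon (catalytic HClO4, THF–H2O) to the diol F1. The primary hydroxyl is silylated (TBSCl, imidazole) to the primary tert-butyldimethylsilyl ether F2. The remaining secondary hydroxyl is acylated (PhOC(S)Cl, pyridine, DMAP) to the phenyl thionocarbonate F3. Bu3SnH and AIBN in refluxing benzene under syringe-pump addition (Barton–McCombie-type radical generation) should then give 5-exo-dig closure to the silyl-protected benzylidene tetrahydrofuran F4. Bu4NF removes the silyl group and the route is rejoined at 10.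

Step 8. Equilibration at C4 may stall or go astray: the 3,4-cis hydroxy ketone can be held as a bicyclic hemiketal, and prolonged base may let the enolate expel O1 (retro-oxa-Michael ring opening). The fallback masks the hydroxyl first and sets out from 12. Selective silylation of the primary alcohol (TBSCl, imidazole) gives the mono-silyl ether F5. Dess–Martin oxidation of the benzylic alcohol gives the silyl-protected cis ketone F6. A short DBU treatment, now free of hemiketal and alkoxide pathways, should give the silyl-protected trans ketone F7. Buffered fluoride (Bu4NF, AcOH) rejoins the route at 14.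

Step 7. Boron may add in part to C4 instead of the benzylic carbon, or the hindered trisubstituted alkene may react sluggishly. The fallback is a Mukaiyama hydration of 10 (Co(acac)2 catalyst, PhSiH3, O2, i-PrOH, then PPh3 to reduce any hydroperoxide). Hydrogen-atom transfer to C4 gives the more stable benzylic radical, which is trapped by oxygen at the benzylic carbon. This should deliver 12 directly as a mixture at C4 and the carbinol centre, both of which step 8 corrects, so the route is rejoined at 12.

Further compounds
F1 | step 6 | (2S,3R)-3-[4-(benzyloxy)-3-methoxyphenyl]-3-({3-[4-(benzyloxy)-3,5-dimethoxyphenyl]prop-2-yn-1-yl}oxy)propane-1,2-diol | COc1cc([C@H]([C@@H](O)CO)OCC#Cc2cc(OC)c(OCc3ccccc3)c(OC)c2)ccc1OCc1ccccc1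
F2 | step 6 | 1-O-tert-butyldimethylsilyl ether of F1 | COc1cc([C@H]([C@@H](O)CO[Si](C)(C)C(C)(C)C)OCC#Cc2cc(OC)c(OCc3ccccc3)c(OC)c2)ccc1OCc1ccccc1
F3 | step 6 | O-phenyl thionocarbonate of F2 at the secondary hydroxyl | COc1cc([C@H]([C@@H](OC(=S)Oc2ccccc2)CO[Si](C)(C)C(C)(C)C)OCC#Cc2cc(OC)c(OCc3ccccc3)c(OC)c2)ccc1OCc1ccccc1
F4 | step 6 | tert-butyldimethylsilyl ether of 10 | COc1cc([C@H]2OC/C(=C\c3cc(OC)c(OCc4ccccc4)c(OC)c3)[C@@H]2CO[Si](C)(C)C(C)(C)C)ccc1OCc1ccccc1
F5 | step 8 | primary tert-butyldimethylsilyl ether of 12 | COc1cc([C@H]2OC[C@H](C(O)c3cc(OC)c(OCc4ccccc4)c(OC)c3)[C@@H]2CO[Si](C)(C)C(C)(C)C)ccc1OCc1ccccc1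
F6 | step 8 | tert-butyldimethylsilyl ether of 13 (3,4-cis ketone) | COc1cc([C@H]2OC[C@H](C(=O)c3cc(OC)c(OCc4ccccc4)c(OC)c3)[C@@H]2CO[Si](C)(C)C(C)(C)C)ccc1OCc1ccccc1
F7 | step 8 | tert-butyldimethylsilyl ether of 14 (all-trans ketone) | COc1cc([C@H]2OC[C@@H](C(=O)c3cc(OC)c(OCc4ccccc4)c(OC)c3)[C@@H]2CO[Si](C)(C)C(C)(C)C)ccc1OCc1ccccc1
F0 | step 7 | none | none
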